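## Structural features

The target is a 2,2-disubstituted chroman: a benzene ring (C4a, C5–C8, C8a) fused to a dihydropyran (O1, C2–C4), with a free hydroxyl on C6 para to O1 and a methyl on C8. The arene is therefore a hydroquinone monoether, easily oxidised, above all as its phenoxide. C2 is the only stereocentre, quaternary and (R), carrying O1, a methyl, ring C3H2 and chain C1'H2; with no neighbouring stereocentre its configuration must come from a reagent or catalyst. The chain (C1'–C8' plus a carboxyl on C8') holds two trisubstituted (E) alkenes, C3'=C4' (methyl on C4') and C7'=C8', the latter conjugated to the acid. Fragile points are the tertiary aryl alkyl ether C2–O1 (ionised by strong Lewis or Brønsted acids, with loss of configuration), the two alkenes (acid-induced cyclisation, no hydrogenation once present), the enoic acid (soft nucleophiles) and the phenol. The real difficulty is C2: its two methylene substituents, C3 and C1', are sterically almost alike, so the centre has to be created together with the ring. The key step exploits that C2 lies between O1 and C1'H2 and bears no hydrogen: when the phenol oxygen closes the pyran ring onto the inner carbon of a palladium-bound C2=C1' alkene, the metal ends on C1' with no β-hydrogen, and the σ-bond can only be captured by CO, which supplies C2'.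

## Logic of the disconnections

**21 to 19 (through 20).** Cut: O6–Si and the ester C–O, no skeletal bond. Reason: the free phenol and acid would quench an organozinc and the phenol is oxidation-prone, so both stay masked until the last flask. Gain: every earlier step runs on a neutral, air-stable compound. Demand: the unmasking may use neither acid, Lewis acid nor oxidant, so fluoride and then hydroxide under argon.

**19 to 11 and 17.** Cut: C2'–C3' (sp3–sp2). Reason: it separates the only chiral part from an achiral chain that already holds both (E) alkenes and the acid oxidation level, and the bond is two atoms away from C2. Gain: convergence into two pieces of similar size. Demand: an sp3 organometal from 11 (namely 18) mild enough for the ester of 17, retention of the vinyl geometry, and no β-hydride elimination.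

**17 to 15 and 16, 15 to 14, 14 to 12.** Cut: C7'=C8' by carbonyl olefination, then C3'–I and C4'–CH3, both made in one carbometalation of an alkyne. Reason: each alkene comes from a reaction with built-in geometry. Gain: 17 is reduced to the commercial compounds 12 and 16. Demand: syn addition with the metal on the terminal carbon, (E)-selective olefination, and a mild oxidation of 14.

**11 to 10 to 9.** Cut: none; functional-group changes at C2' only (C–I from C–OH from the ester). Reason: the iodide is the zinc precursor and the ester is what the key step delivers. Gain: two routine steps link the coupling partner to the key-step product. Demand: neutral conditions that leave the silyl ether and C2–O1 alone.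

**9 to 8.** Cut: O1–C2 and C1'–C2'. Reason: both bonds flank the quaternary carbon, so one catalytic event creates the ring, the stereocentre and C2' at the right oxidation level. Gain: a chiral bicycle becomes an achiral open-chain phenol plus a one-carbon carbonyl unit. Demand: ligand control over the enantiotopic alkene faces, an alkylpalladium without β-hydrogen, and an O6 group in 8 that survives quinone, trifluoroacetate and methanol and later leaves without acid. For this reason 8 carries a silyl ether and not a methyl ether, whose late removal would need a Lewis acid able to ionise C2–O1 or a nucleophile that attacks the enoate.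

**8 to 7 to 6 to 4 and 5.** Cut: C2=C1' (ketone methylenation), then C3–C4 (made as a C=C bond from aldehyde and ylide, then hydrogenated). Reason: the four-carbon arm is built on an ortho-formyl phenol by two olefinations, without an organometal next to a free phenol. Gain: 8 is reduced to 4 and commercial 5. Demand: hydrogenation must stop at the C=C bond, and the methylenation needs excess ylide because of the acidic phenol.

**4 to 3 to 2 to 1.** Cut: O6–Si, then the O6–CH3 exchange, then C4–C4a (formyl carbon onto the ring). Reason: 1 is commercial with its two oxygens already differentiated and only one ortho position free, and the methyl-to-silyl exchange is placed on the aldehyde, where there is no stereocentre or alkene and the chelated ortho-hydroxyl steers silylation to O6. Gain: a single commercial phenol. Demand: ortho-selective formylation, a demethylation that spares the aldehyde, and site-selective silylation.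

## Other disconnections considered

**Alternative 1:** The cut removes three bonds of the benzene ring (C8a–C4a, C5–C6, C6–C7). The arene is built last from a carbene carbon (C8a), an isopropenyl unit (C8, its methyl, C7), an alkyne (C4a, C5) and CO (C6), and the pyran ring follows because carbene oxygen and alkyne are already joined through O1–C2–C3–C4.
- Forward: the tertiary alkynol A3 would be made from farnesol A4 (Sharpless epoxidation, reductive opening to the 1,3-diol, sulfonylation of the primary hydroxyl, displacement by acetylide). It would be converted into the alkoxy(isopropenyl)carbene complex A2 of Cr(CO)5, and heating A2 would give the chromanol A1 by a Dötz benzannulation.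
- In favour: C2 is set by a very dependable asymmetric reaction on an allylic alcohol; the whole chain with its (E)-C3'=C4' bond comes from the terpene pool without fragment coupling; C6–OH arrives free from the inserted CO. On these three points the alternative is equal or better.
- Against: the alkoxy group must come from a hindered tertiary alcohol, the least favourable case for making such carbenes. Chromium is stoichiometric. The tether forces the alkyne substituent next to the carbene carbon, where cyclobutenone, furan and indene-type pathways compete. A1 ends in a gem-dimethyl alkene, so the acid needs a late allylic oxidation of the (E)-methyl (SeO2, then Pinnick oxidation) beside a second trisubstituted alkene and a chromanol that must be protected.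
- Comparison: on structure it solves the chain but leaves the C8' oxidation level open, where the chosen plan builds the acid in with 17. On mechanism its enantio-determining step is the more secure, its ring-forming step the less predictable. On step count the two are close (about ten to eleven against eleven in the longest line), so step economy decides nothing.

**Alternative 2:** The cut is O1–C8a together with C4–C4a; the chroman derives from a para-substituted phenol whose side chain first sits on the future C8a.
- Forward: the phenol A7 would be oxidised with PhI(OAc)2 to the spirodienone A6 (tertiary hydroxyl onto the ipso carbon), and BF3·OEt2 in the same flask would induce the dienone–phenol shift of C4 to C4a to give the chromanol A5. A7 could come from (R)-linalool A8 by hydroboration of the vinyl group and Suzuki–Miyaura coupling with 4-bromo-3-methylphenol A9.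
- In favour: the stereocentre is bought, not made, if A8 of adequate enantiopurity is at hand; ring formation needs no transition metal, ligand or CO; the phenol is released in the same operation; A5 is reached in about three steps. On cost and directness of access to the nucleus it is equal or better.
- Against: the 1,2-shift has three courses (C4 to C4a, C4 to the methyl-bearing C8, or oxygen migration) and only the first is right. BF3 acts on a compound with a tertiary ether at C2 and a trisubstituted alkene, so ionisation at C2 and cation–olefin cyclisation are conceivable, and the oxidant may attack the alkene. A5 holds only C1'–C4' with two methyls, so C5'–C8' and the acid need an (E)-selective allylic oxidation, an sp3–sp3 allylic coupling and phenol protection, five or more further steps.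
- Comparison: on structure it is better on the nucleus and clearly worse on the chain (linear extension through C–H oxidation against convergent coupling of a stereodefined iodo dienoate). On mechanism a cationic rearrangement next to the stereocentre stands against neutral palladium chemistry that never ionises C2–O1. Overall length is similar or slightly greater.

**Alternative 3:** The cut takes C4 out of the ring (C3–C4 and C4–C4a) and leads back to a five-membered coumaranone.
- Forward: the coumaranone A11, activated by AlMe3, would add trimethylsilyldiazomethane at its C3 ketone, and a 1,2-aryl shift with loss of N2 would give the chroman-3-one A10. A11 would come from the enol carbonate A12 by palladium-catalysed decarboxylative asymmetric allylation (Tsuji–Trost type).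
- In favour: the quaternary centre is made on a flat five-ring enolate by a well-developed catalytic method, remote from the arene substituents; no CO and no stoichiometric quinone are needed; the allyl group already contains C1'. As a catalytic asymmetric entry it is the equal of the chosen plan.
- Against: A10 has a C3 ketone the target lacks, so an oxidation level is introduced only to be removed (two to three steps). Migration of the aryl group in preference to the quaternary C2 is not assured, so a chroman-4-one or an epoxide may form. The allyl alkene sits at C2'=C3', the wrong place, and must be cleaved to a C2' aldehyde and reduced before the chain can be attached as in the chosen plan. The phenol is again a methyl ether.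
- Comparison: on structure it converges on an alcohol equivalent to 10 but needs roughly ten steps to get there instead of eight. On mechanism the diazo ring expansion is less selective than the oxypalladation–carbonylation, which delivers C2' directly at the right oxidation level. On step economy it is clearly worse.

Key step: step 7

Assumption on the sense of induction: (S,S)-Bn-BOXAX, that is (S)-2,2'-bis[(4S)-4-benzyl-4,5-dihydro-1,3-oxazol-2-yl]-1,1'-binaphthyl, is taken to give (S)-9 by analogy with closely related 2-(3-methylbut-3-enyl)phenols; if 8 responded in the opposite sense, the (R,R)-ligand would be used and nothing else changes.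

Remark on descriptors: 9, 10, 11 and 18 are (S) while 19, 20 and 21 are (R), although the arrangement at C2 is never altered; only the CIP rank of C1' against C3 changes once C2' carries carbon instead of oxygen, iodine or zinc.

## Route

Step 1
Reactants: 1 4-methoxy-2-methylphenol
Product: 2 2-hydroxy-5-methoxy-3-methylbenzaldehyde
Conditions: MgCl2, Et3N, (CH2O)n, MeCN, reflux; then 1 M HCl
Reagents that add atoms: formaldehyde (as paraformaldehyde), C=O
Why: Casnati–Skattebøl ortho-formylation: the magnesium phenoxide delivers formaldehyde to the only free ortho position, and the benzylic alkoxide is oxidised to the aldehyde by a second formaldehyde in an Oppenauer-type hydride transfer.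

Step 2
Reactants: 2 2-hydroxy-5-methoxy-3-methylbenzaldehyde
Product: 3 2,5-dihydroxy-3-methylbenzaldehyde
Conditions: BBr3 (3 equiv), CH2Cl2, −78 °C to 0 °C; then H2O
Reagents that add atoms: none
Why: Lewis-acid demethylation of an aryl methyl ether (bromide attacks the O-methyl carbon of the boron adduct in an SN2 step); it is placed here because 2 has no stereocentre, alkene or tertiary ether that BBr3 could damage, and the temperature is kept low to spare the aldehyde.

Step 3
Reactants: 3 2,5-dihydroxy-3-methylbenzaldehyde
Product: 4 2-hydroxy-3-methyl-5-[(triisopropylsilyl)oxy]benzaldehyde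
Conditions: TIPSCl (1.05 equiv), imidazole, CH2Cl2, 0 °C to rt
Reagents that add atoms: chlorotriisopropylsilane, CC(C)[Si](Cl)(C(C)C)C(C)C
Why: Imidazole-mediated silylation of a phenol; the C2 hydroxyl is hydrogen-bonded to the formyl oxygen and flanked on both sides, so the bulky chloride should react at the C5 hydroxyl only. The triisopropylsilyl ether is chosen because it should resist ylides, hydride, zinc and slightly acidic methanol and leaves with fluoride at the end.

Step 4
Reactants: 4 2-hydroxy-3-methyl-5-[(triisopropylsilyl)oxy]benzaldehyde; 5 1-(triphenylphosphoranylidene)propan-2-one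
Product: 6 (3E)-4-{2-hydroxy-3-methyl-5-[(triisopropylsilyl)oxy]phenyl}but-3-en-2-one
Conditions: toluene, 90 °C
Reagents that add atoms: none
Why: Wittig reaction of a stabilised ylide with an aryl aldehyde, which should give the (E)-enone; the ylide is too weakly basic to be consumed by the phenol, and the geometry is erased in step 5.

Step 5
Reactants: 6 (3E)-4-{2-hydroxy-3-methyl-5-[(triisopropylsilyl)oxy]phenyl}but-3-en-2-one
Product: 7 4-{2-hydroxy-3-methyl-5-[(triisopropylsilyl)oxy]phenyl}butan-2-one
Conditions: H2 (1 atm), Pd/C, EtOAc, rt
Reagents that add atoms: none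
Why: Heterogeneous hydrogenation of the conjugated C=C bond; the isolated ketone and the aryl silyl ether should not be reduced at balloon pressure, and there is no benzylic C–O bond to cleave. 7 may sit partly as its cyclic hemiketal, which reopens in step 6.

Step 6
Reactants: 7 4-{2-hydroxy-3-methyl-5-[(triisopropylsilyl)oxy]phenyl}butan-2-one
Product: 8 2-methyl-6-(3-methylbut-3-en-1-yl)-4-[(triisopropylsilyl)oxy]phenol
Conditions: Ph3PCH3Br (3.5 equiv), n-BuLi (3.3 equiv), THF, 0 °C; then 7, 0 °C to rt
Reagents that add atoms: methyltriphenylphosphonium bromide (source of the CH2 group), C[P+](c1ccccc1)(c1ccccc1)c1ccccc1.[Br-]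
Why: Wittig methylenation of a methyl ketone with the non-stabilised ylide; one equivalent of ylide is taken up by the phenol and returned on work-up, hence the excess. The 1,1-disubstituted alkene is the C2=C1' unit for the key step.

Step 7
Reactants: 8 2-methyl-6-(3-methylbut-3-en-1-yl)-4-[(triisopropylsilyl)oxy]phenol
Product: 9 methyl 2-{(2S)-2,8-dimethyl-6-[(triisopropylsilyl)oxy]chroman-2-yl}acetate
Conditions: Pd(OCOCF3)2 (5 mol%), (S,S)-Bn-BOXAX (20 mol%), p-benzoquinone (4 equiv), CO (1 atm), MeOH, rt
Reagents that add atoms: carbon monoxide, [C-]#[O+]; methanol, CO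
Why: Wacker-type oxypalladation followed by alkoxycarbonylation: the cationic bis(oxazoline) complex of divalent palladium binds the 1,1-disubstituted alkene of 8 and the phenol oxygen attacks the inner alkene carbon, forming O1–C2 and leaving palladium on C1'. This σ-alkylpalladium has only the fully substituted C2 in the β-position, so β-hydride elimination is impossible; CO inserts and methanol cleaves the acylpalladium to the methyl ester (C1'–C2'), releasing zerovalent palladium that p-benzoquinone returns to the divalent state. The closest known reaction type is the enantioselective oxypalladation–carbonylation domino of 2-(3-methylbut-3-enyl)phenols under binaphthyl bis(oxazoline) control, from whose substrates 8 differs only in the arene substituents. The pyran ring closes in the 6-exo-trig mode. The new stereocentre C2 is set in the oxypalladation event by the ligand alone, whose axial and central chirality should let only one enantiotopic alkene face (methyl against C1'H2) sit on the metal while the tethered phenol attacks; the (S,S)-ligand is expected to give (S)-9. The step needs enantiofacial selectivity (ligand), capture by CO instead of elimination (no β-hydrogen) and attack by the phenol instead of methanol (intramolecular six-ring closure). The silyl ether on O6 keeps the arene from being a free hydroquinone that the quinone could oxidise, and it should tolerate the trace of trifluoroacetic acid in methanol at room temperature.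

Step 8
Reactants: 9 methyl 2-{(2S)-2,8-dimethyl-6-[(triisopropylsilyl)oxy]chroman-2-yl}acetate
Product: 10 2-{(2S)-2,8-dimethyl-6-[(triisopropylsilyl)oxy]chroman-2-yl}ethan-1-ol
Conditions: LiAlH4, Et2O, 0 °C; then aqueous NaOH work-up
Reagents that add atoms: none
Why: Hydride reduction of the methyl ester to the primary alcohol; the hindered aryl silyl ether and the chroman should be inert at 0 °C, and the quaternary centre is not involved.

Step 9
Reactants: 10 2-{(2S)-2,8-dimethyl-6-[(triisopropylsilyl)oxy]chroman-2-yl}ethan-1-ol
Product: 11 {[(2S)-2-(2-iodoethyl)-2,8-dimethylchroman-6-yl]oxy}triisopropylsilane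
Conditions: PPh3, imidazole, I2, CH2Cl2, 0 °C to rt
Reagents that add atoms: iodine, II
Why: Appel-type iodination: the alkoxyphosphonium ion is displaced by iodide in an SN2 step at the unhindered primary C2'; the medium is neutral, so the tertiary ether at C2 cannot ionise.

Step 10
Reactants: 12 pent-4-yn-1-ol
Product: 14 (4E)-5-iodo-4-methylpent-4-en-1-ol, via alkenylalane alkoxide 13 (not isolated)
Conditions: AlMe3 (3 equiv), Cp2ZrCl2 (0.25 equiv), CH2Cl2, 0 °C to rt; then I2, THF, −30 °C to 0 °C; aqueous potassium sodium tartrate
Reagents that add atoms: trimethylaluminium, C[Al](C)C; iodine, II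
Why: Zirconium-catalysed carboalumination of a terminal alkyne (Negishi carboalumination): methyl and aluminium add syn with aluminium on the terminal carbon, and iodine cleaves the C–Al bond with retention, which fixes the (E) geometry of the future C3'=C4' bond. The hydroxyl is masked in the flask as its aluminium alkoxide.

Step 11
Reactants: 14 (4E)-5-iodo-4-methylpent-4-en-1-ol
Product: 15 (4E)-5-iodo-4-methylpent-4-enal
Conditions: Dess–Martin periodinane, CH2Cl2, 0 °C to rt
Reagents that add atoms: none
Why: Dess–Martin oxidation of a primary alcohol to the aldehyde under near-neutral conditions; the vinyl iodide is a spectator, and the volatile aldehyde is used at once.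

Step 12
Reactants: 15 (4E)-5-iodo-4-methylpent-4-enal; 16 ethyl 2-(triphenylphosphoranylidene)propanoate
Product: 17 ethyl (2E,6E)-7-iodo-2,6-dimethylhepta-2,6-dienoate
Conditions: CH2Cl2, rt
Reagents that add atoms: none
Why: Wittig reaction of a stabilised α-branched ylide with an aliphatic aldehyde, which should give the (E)-2-methyl enoate (ester trans to the chain) with high selectivity.

Step 13
Reactants: 11 {[(2S)-2-(2-iodoethyl)-2,8-dimethylchroman-6-yl]oxy}triisopropylsilane; 17 ethyl (2E,6E)-7-iodo-2,6-dimethylhepta-2,6-dienoate
Product: 19 ethyl (2E,6E)-9-{(2R)-2,8-dimethyl-6-[(triisopropylsilyl)oxy]chroman-2-yl}-2,6-dimethylnona-2,6-dienoate, via alkylzinc iodide 18 (not isolated)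
Conditions: Zn dust (activated with BrCH2CH2Br and Me3SiCl), LiCl, THF, 40 °C; then 17, PdCl2(dppf) (5 mol%), THF, rt to 40 °C
Reagents that add atoms: none
Why: Negishi cross-coupling: LiCl-assisted insertion of zinc into the primary C–I bond gives 18, which transmetalates to the alkenylpalladium iodide formed from 17. Oxidative addition and reductive elimination proceed with retention, so the (E) geometry of C3'=C4' is carried over, and the organozinc tolerates the ester and the silyl ether. The bidentate phosphine should favour reductive elimination over β-hydride elimination.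

Step 14
Reactants: 19 ethyl (2E,6E)-9-{(2R)-2,8-dimethyl-6-[(triisopropylsilyl)oxy]chroman-2-yl}-2,6-dimethylnona-2,6-dienoate
Product: 21 (2E,6E)-9-[(2R)-6-hydroxy-2,8-dimethylchroman-2-yl]-2,6-dimethylnona-2,6-dienoic acid, via phenol ethyl ester 20 (not isolated)
Conditions: Bu4NF, THF, 0 °C; then LiOH·H2O, MeOH/H2O, 45 °C, argon; then 1 M HCl to pH 3, 0 °C
Reagents that add atoms: lithium hydroxide (its oxygen becomes the hydroxyl oxygen of the acid), [Li+].[OH-]
Why: Fluoride cleaves the aryl Si–O bond, then hydroxide saponifies the ethyl ester by addition–elimination at the acyl carbon. No acid or Lewis acid meets the tertiary ether or the alkenes before the cold final acidification, and air is excluded because the phenoxide of a hydroquinone monoether oxidises easily.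

## Compound list

1 | 4-methoxy-2-methylphenol | COc1ccc(O)c(C)c1 | starting material
2 | 2-hydroxy-5-methoxy-3-methylbenzaldehyde | COc1cc(C)c(O)c(C=O)c1 | intermediate
3 | 2,5-dihydroxy-3-methylbenzaldehyde | Cc1cc(O)cc(C=O)c1O | intermediate
4 | 2-hydroxy-3-methyl-5-[(triisopropylsilyl)oxy]benzaldehyde | Cc1cc(O[Si](C(C)C)(C(C)C)C(C)C)cc(C=O)c1O | intermediate
5 | 1-(triphenylphosphoranylidene)propan-2-one | CC(=O)C=P(c1ccccc1)(c1ccccc1)c1ccccc1 | starting material
6 | (3E)-4-{2-hydroxy-3-methyl-5-[(triisopropylsilyl)oxy]phenyl}but-3-en-2-one | CC(=O)/C=C/c1cc(O[Si](C(C)C)(C(C)C)C(C)C)cc(C)c1O | intermediate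
7 | 4-{2-hydroxy-3-methyl-5-[(triisopropylsilyl)oxy]phenyl}butan-2-one | CC(=O)CCc1cc(O[Si](C(C)C)(C(C)C)C(C)C)cc(C)c1O | intermediate
8 | 2-methyl-6-(3-methylbut-3-en-1-yl)-4-[(triisopropylsilyl)oxy]phenol | C=C(C)CCc1cc(O[Si](C(C)C)(C(C)C)C(C)C)cc(C)c1O | intermediate
9 | methyl 2-{(2S)-2,8-dimethyl-6-[(triisopropylsilyl)oxy]chroman-2-yl}acetate | COC(=O)C[C@]1(C)CCc2cc(O[Si](C(C)C)(C(C)C)C(C)C)cc(C)c2O1 | intermediate
10 | 2-{(2S)-2,8-dimethyl-6-[(triisopropylsilyl)oxy]chroman-2-yl}ethan-1-ol | OCC[C@]1(C)CCc2cc(O[Si](C(C)C)(C(C)C)C(C)C)cc(C)c2O1 | intermediate
11 | {[(2S)-2-(2-iodoethyl)-2,8-dimethylchroman-6-yl]oxy}triisopropylsilane | ICC[C@]1(C)CCc2cc(O[Si](C(C)C)(C(C)C)C(C)C)cc(C)c2O1 | intermediate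
12 | pent-4-yn-1-ol | C#CCCCO | starting material
13 | dimethyl{(1E)-5-[(dimethylalumanyl)oxy]-2-methylpent-1-en-1-yl}alumane | C[Al](C)/C=C(\C)CCCO[Al](C)C | intermediate
14 | (4E)-5-iodo-4-methylpent-4-en-1-ol | C/C(=C\I)CCCO | intermediate
15 | (4E)-5-iodo-4-methylpent-4-enal | C/C(=C\I)CCC=O | intermediate
16 | ethyl 2-(triphenylphosphoranylidene)propanoate | CCOC(=O)C(C)=P(c1ccccc1)(c1ccccc1)c1ccccc1 | starting material
17 | ethyl (2E,6E)-7-iodo-2,6-dimethylhepta-2,6-dienoate | CCOC(=O)/C(C)=C/CC/C(C)=C/I | intermediate
18 | {2-[(2S)-2,8-dimethyl-6-[(triisopropylsilyl)oxy]chroman-2-yl]ethyl}zinc iodide | I[Zn]CC[C@]1(C)CCc2cc(O[Si](C(C)C)(C(C)C)C(C)C)cc(C)c2O1 | intermediate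
19 | ethyl (2E,6E)-9-{(2R)-2,8-dimethyl-6-[(triisopropylsilyl)oxy]chroman-2-yl}-2,6-dimethylnona-2,6-dienoate | CCOC(=O)/C(C)=C/CC/C(C)=C/CC[C@]1(C)CCc2cc(O[Si](C(C)C)(C(C)C)C(C)C)cc(C)c2O1 | intermediate
20 | ethyl (2E,6E)-9-[(2R)-6-hydroxy-2,8-dimethylchroman-2-yl]-2,6-dimethylnona-2,6-dienoate | CCOC(=O)/C(C)=C/CC/C(C)=C/CC[C@]1(C)CCc2cc(O)cc(C)c2O1 | intermediate
21 | (2E,6E)-9-[(2R)-6-hydroxy-2,8-dimethylchroman-2-yl]-2,6-dimethylnona-2,6-dienoic acid | C/C(=C\CC[C@]1(C)CCc2cc(O)cc(C)c2O1)CC/C=C(\C)C(=O)O | target

## Step count and least certain steps

Total step count: 14. Longest linear sequence: 11 steps (steps 1–9, 13 and 14, from 1 to 21). The branch from 12 to 17 has 3 steps (10–12).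

**Step 7 (key step).** Enantiofacial discrimination may be insufficient, because the future C5 carries hydrogen where the established substrates carry a substituent that helps the ligand read the arene. Turnover may also stall through precipitation of palladium metal under CO, or the silyl ether may be partly lost in acidic methanol.
Fallback (sets out from 7, comes back at 10): the stereocentre would be made by palladium-catalysed asymmetric allylic etherification.
- Horner–Wadsworth–Emmons reaction of 7 with triethyl phosphonoacetate (NaH in excess, THF), with removal of the minor (Z)-isomer, would give ethyl (2E)-5-{2-hydroxy-3-methyl-5-[(triisopropylsilyl)oxy]phenyl}-3-methylpent-2-enoate F1.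
- Reduction with (i-Bu)2AlH would give 2-[(3E)-5-hydroxy-3-methylpent-3-en-1-yl]-6-methyl-4-[(triisopropylsilyl)oxy]phenol F2.
- Methyl chloroformate and pyridine at low temperature should acylate the primary hydroxyl in preference to the hindered phenol and give (2E)-5-{2-hydroxy-3-methyl-5-[(triisopropylsilyl)oxy]phenyl}-3-methylpent-2-en-1-yl methyl carbonate F3.
- Ionisation of F3 with Pd2(dba)3 and the chiral bis(2-diphenylphosphinobenzamide) ligand of trans-cyclohexane-1,2-diamine (CH2Cl2, acetic acid), then attack of the phenol on the more substituted allyl terminus, should give {[(2S)-2-ethenyl-2,8-dimethylchroman-6-yl]oxy}triisopropylsilane F4.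
- Hydroboration of F4 with 9-BBN and oxidation with NaBO3 would give 10.

**Step 13.** Zinc insertion may be slow or incomplete, with Wurtz-type homocoupling or protonation of 18 by adventitious water, and β-hydride elimination may compete in the coupling.
Fallback (sets out from 11, comes back at 19): a B-alkyl Suzuki–Miyaura coupling. Iodine–lithium exchange on 11 with t-BuLi (Et2O, −78 °C) and trapping with 9-methoxy-9-borabicyclo[3.3.1]nonane would give lithium {2-[(2R)-2,8-dimethyl-6-[(triisopropylsilyl)oxy]chroman-2-yl]ethyl}(methoxy)-9-borabicyclo[3.3.1]nonan-9-uide F5. F5 would be coupled in the same flask with 17 (PdCl2(dppf), K3PO4, DMF/H2O) to give 19.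

**Step 14.** The phenoxide may be oxidised during the warm basic hydrolysis, or the hindered α-methyl enoate may hydrolyse so slowly that prolonged heating is needed.
Fallback (sets out from 17, uses 18, comes back at 21): the ester is exchanged before the coupling so that no aqueous hydroxide is needed at the end.
- 17 would be saponified with LiOH to (2E,6E)-7-iodo-2,6-dimethylhepta-2,6-dienoic acid F6.
- F6 would be esterified with 2-(trimethylsilyl)ethanol (carbodiimide, 4-dimethylaminopyridine) to 2-(trimethylsilyl)ethyl (2E,6E)-7-iodo-2,6-dimethylhepta-2,6-dienoate F7.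
- F7 would be coupled with 18 as in step 13 to give 2-(trimethylsilyl)ethyl (2E,6E)-9-{(2R)-2,8-dimethyl-6-[(triisopropylsilyl)oxy]chroman-2-yl}-2,6-dimethylnona-2,6-dienoate F8.
- Bu4NF in THF should then remove both silicon-based groups from F8 and give 21 after mild acidification.

**Step 6.** Methylenation may stay incomplete, because the basic ylide turns the keto-phenol into its phenoxide or cyclic hemiketal alkoxide and enolises the methyl ketone.
Fallback (sets out from 7, comes back at 8): a Peterson olefination. Addition of Me3SiCH2MgCl (excess, with CeCl3 to suppress enolisation) to 7 would give 2-[3-hydroxy-3-methyl-4-(trimethylsilyl)butyl]-6-methyl-4-[(triisopropylsilyl)oxy]phenol F9, and KH in THF would eliminate silanolate from F9 to give 8.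

## Further compounds

F1 | step 7 | ethyl (2E)-5-{2-hydroxy-3-methyl-5-[(triisopropylsilyl)oxy]phenyl}-3-methylpent-2-enoate | CCOC(=O)/C=C(\C)CCc1cc(O[Si](C(C)C)(C(C)C)C(C)C)cc(C)c1O
F2 | step 7 | 2-[(3E)-5-hydroxy-3-methylpent-3-en-1-yl]-6-methyl-4-[(triisopropylsilyl)oxy]phenol | OC/C=C(\C)CCc1cc(O[Si](C(C)C)(C(C)C)C(C)C)cc(C)c1O
F3 | step 7 | (2E)-5-{2-hydroxy-3-methyl-5-[(triisopropylsilyl)oxy]phenyl}-3-methylpent-2-en-1-yl methyl carbonate | COC(=O)OC/C=C(\C)CCc1cc(O[Si](C(C)C)(C(C)C)C(C)C)cc(C)c1O
F4 | step 7 | {[(2S)-2-ethenyl-2,8-dimethylchroman-6-yl]oxy}triisopropylsilane | C=C[C@]1(C)CCc2cc(O[Si](C(C)C)(C(C)C)C(C)C)cc(C)c2O1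
F5 | step 13 | lithium {2-[(2R)-2,8-dimethyl-6-[(triisopropylsilyl)oxy]chroman-2-yl]ethyl}(methoxy)-9-borabicyclo[3.3.1]nonan-9-uide | [Li+].CO[B-]1(CC[C@]2(C)CCc3cc(O[Si](C(C)C)(C(C)C)C(C)C)cc(C)c3O2)C2CCCC1CCC2
F6 | step 14 | (2E,6E)-7-iodo-2,6-dimethylhepta-2,6-dienoic acid | OC(=O)/C(C)=C/CC/C(C)=C/I
F7 | step 14 | 2-(trimethylsilyl)ethyl (2E,6E)-7-iodo-2,6-dimethylhepta-2,6-dienoate | C[Si](C)(C)CCOC(=O)/C(C)=C/CC/C(C)=C/I
F8 | step 14 | 2-(trimethylsilyl)ethyl (2E,6E)-9-{(2R)-2,8-dimethyl-6-[(triisopropylsilyl)oxy]chroman-2-yl}-2,6-dimethylnona-2,6-dienoate | C[Si](C)(C)CCOC(=O)/C(C)=C/CC/C(C)=C/CC[C@]1(C)CCc2cc(O[Si](C(C)C)(C(C)C)C(C)C)cc(C)c2O1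
F9 | step 6 | 2-[3-hydroxy-3-methyl-4-(trimethylsilyl)butyl]-6-methyl-4-[(triisopropylsilyl)oxy]phenol (racemic) | C[Si](C)(C)CC(C)(O)CCc1cc(O[Si](C(C)C)(C(C)C)C(C)C)cc(C)c1O
A1 | alternative 1 | (2R)-2-[(3E)-4,8-dimethylnona-3,7-dien-1-yl]-2,8-dimethylchroman-6-ol | CC(C)=CCC/C(C)=C/CC[C@]1(C)CCc2cc(O)cc(C)c2O1
A2 | alternative 1 | pentacarbonyl[(prop-1-en-2-yl){[(5R,8E)-5,9,13-trimethyltetradeca-8,12-dien-1-yn-5-yl]oxy}methylidene]chromium | C=C(C)C(O[C@@](C)(CCC#C)CC/C=C(\C)CCC=C(C)C)=[Cr](=C=O)(=C=O)(=C=O)(=C=O)=C=O
A3 | alternative 1 | (5R,8E)-5,9,13-trimethyltetradeca-8,12-dien-1-yn-5-ol | CC(C)=CCC/C(C)=C/CC[C@](O)(C)CCC#C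
A4 | alternative 1 | (2E,6E)-3,7,11-trimethyldodeca-2,6,10-trien-1-ol (farnesol) | CC(C)=CCC/C(C)=C/CC/C(C)=C/CO
A5 | alternative 2 | (2R)-2,8-dimethyl-2-(4-methylpent-3-en-1-yl)chroman-6-ol | CC(C)=CCC[C@]1(C)CCc2cc(O)cc(C)c2O1
A6 | alternative 2 | (2R)-2,6-dimethyl-2-(4-methylpent-3-en-1-yl)-1-oxaspiro[4.5]deca-6,9-dien-8-one (both configurations at C5) | CC1=CC(=O)C=CC12CC[C@@](C)(CCC=C(C)C)O2
A7 | alternative 2 | 4-[(3R)-3-hydroxy-3,7-dimethyloct-6-en-1-yl]-3-methylphenol | Cc1cc(O)ccc1CC[C@](C)(O)CCC=C(C)C
A8 | alternative 2 | (3R)-3,7-dimethylocta-1,6-dien-3-ol ((R)-linalool) | C=C[C@](C)(O)CCC=C(C)C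
A9 | alternative 2 | 4-bromo-3-methylphenol | Cc1cc(O)ccc1Br
A10 | alternative 3 | (2R)-2-allyl-6-methoxy-2,8-dimethylchroman-3-one | C=CC[C@]1(C)C(=O)Cc2cc(OC)cc(C)c2O1
A11 | alternative 3 | (2R)-2-allyl-5-methoxy-2,7-dimethyl-1-benzofuran-3(2H)-one | C=CC[C@]1(C)C(=O)c2cc(OC)cc(C)c2O1
A12 | alternative 3 | allyl 5-methoxy-2,7-dimethyl-1-benzofuran-3-yl carbonate | C=CCOC(=O)Oc1c(C)oc2c(C)cc(OC)cc12
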